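**Plan**
- Retrosynthesis: the three MOM ethers come off last; the C2=C3 double bond is traced back to a tertiary alcohol at C3; the C3–C4 bond is then cut, followed by the aryl ether bond O1–C2 and the two aryl–prenyl bonds.
- Enabling feature: C4 is a ketone carbon bonded to ring A, C3 carries ring B, and the two are linked through O1–C2. Ring C can therefore be closed by joining a ring A formyl carbon, used as an acyl anion, to the carbonyl carbon of a ring B aryl ketone.
- Forward order: the ring A piece is made by C-diprenylation and bis-MOM protection, the ring B piece by MOM protection and alpha-bromination. The two are joined through the O1–C2 ether, ring C (the only ring that is built) is closed by carbene catalysis, and dehydration and deprotection finish the route.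
- Stereochemistry: the target is achiral. The single stereocentre that appears (C3 of the benzoin product) is formed as a racemate and erased by the dehydration.

Key step: step 6

Assumption: both phenolic building blocks are taken as purchasable, and an achiral carbene catalyst is used because the C3 centre does not survive to the target.

**Step 1**
Reactants: 1 2,4,6-trihydroxybenzaldehyde; 2 1-bromo-3-methylbut-2-ene (prenyl bromide)
Product: 3 2,4,6-trihydroxy-3,5-bis(3-methylbut-2-enyl)benzaldehyde
Conditions: 2 (2.2 equiv), KOH (10% aq), 0 °C → rt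
Reagents that add atoms: none
Why: Phenoxide C-alkylation of an acylphloroglucinol: in water the polyphenolate reacts with the allylic bromide at its ring carbons, and C3 and C5 are the only free and equivalent positions, so the double alkylation is regiochemically unambiguous, although O-alkylated and over-alkylated material will have to be separated.

**Step 2**
Reactants: 3 2,4,6-trihydroxy-3,5-bis(3-methylbut-2-enyl)benzaldehyde
Product: 4 2-hydroxy-4,6-bis(methoxymethoxy)-3,5-bis(3-methylbut-2-enyl)benzaldehyde
Conditions: MOMCl (2.2 equiv), i-Pr2NEt, CH2Cl2, 0 °C → rt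
Reagents that add atoms: chloromethyl methyl ether, COCCl
Why: Base-mediated MOM ether formation: the para hydroxyl and one ortho hydroxyl are etherified while the other ortho hydroxyl stays free in its hydrogen bond to the formyl oxygen, and the symmetry of 3 makes the two ortho hydroxyls equivalent, so one bis-ether should result.

**Step 3**
Reactants: 5 1-(4-hydroxy-2-methoxyphenyl)ethanone
Product: 6 1-[2-methoxy-4-(methoxymethoxy)phenyl]ethanone
Conditions: MOMCl, i-Pr2NEt, CH2Cl2, 0 °C → rt
Reagents that add atoms: chloromethyl methyl ether, COCCl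
Why: MOM ether formation on the only free phenol masks it for the enolate chemistry and the alkylation that follow.

**Step 4**
Reactants: 6 1-[2-methoxy-4-(methoxymethoxy)phenyl]ethanone
Product: 8 2-bromo-1-[2-methoxy-4-(methoxymethoxy)phenyl]ethanone, via silyl enol ether 7 (not isolated)
Conditions: LiN(SiMe3)2, Me3SiCl, THF, −78 °C; then NBS, 0 °C
Reagents that add atoms: N-bromosuccinimide, O=C1CCC(=O)N1Br
Why: Kinetic enolisation and O-silylation followed by electrophilic bromination of the silyl enol ether puts one bromine on the methyl carbon without free acid, so the MOM acetal and the electron-rich ring should stay intact.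

**Step 5**
Reactants: 4 2-hydroxy-4,6-bis(methoxymethoxy)-3,5-bis(3-methylbut-2-enyl)benzaldehyde; 8 2-bromo-1-[2-methoxy-4-(methoxymethoxy)phenyl]ethanone
Product: 9 2,4-bis(methoxymethoxy)-6-{2-[2-methoxy-4-(methoxymethoxy)phenyl]-2-oxoethoxy}-3,5-bis(3-methylbut-2-enyl)benzaldehyde
Conditions: K2CO3, DMF, 0 °C → rt
Reagents that add atoms: none
Why: Williamson ether synthesis: the phenoxide of 4 displaces bromide from the reactive alpha-bromo ketone by SN2, and a carbonate base at room temperature is chosen so that the product does not go on to aldol condensation of its OCH2 group with the formyl group (Rap–Stoermer pathway).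

**Step 6**
Reactants: 9 2,4-bis(methoxymethoxy)-6-{2-[2-methoxy-4-(methoxymethoxy)phenyl]-2-oxoethoxy}-3,5-bis(3-methylbut-2-enyl)benzaldehyde
Product: 10 rac-3-hydroxy-3-[2-methoxy-4-(methoxymethoxy)phenyl]-5,7-bis(methoxymethoxy)-6,8-bis(3-methylbut-2-enyl)chroman-4-one
Conditions: 2-(pentafluorophenyl)-6,7-dihydro-5H-pyrrolo[2,1-c][1,2,4]triazol-2-ium tetrafluoroborate (20 mol%), Et3N (20 mol%), toluene, 40 °C
Reagents that add atoms: none
Why: The triazolylidene released by Et3N adds to the formyl carbon of 9 and proton transfer gives the Breslow intermediate, in which the former aldehyde carbon (C4) is nucleophilic; it attacks the tethered aryl ketone carbon (C3), and proton shift with loss of the carbene restores the C4 carbonyl and leaves the tertiary alcohol at C3. The closest known reaction type is the carbene-catalysed intramolecular crossed aldehyde–ketone benzoin reaction that turns 2-(2-oxoalkoxy)benzaldehydes into 3-hydroxychroman-4-ones. Ring C closes in a 6-exo-trig mode, with the ketone C=O outside the new six-membered ring made up of C4, C4a, C8a, O1, C2 and C3. The C3 stereocentre is not controlled, since the catalyst is achiral and the substrate has no other stereogenic element, so a racemate is expected, which is acceptable because step 7 removes this centre. The step needs the aldehyde to act as donor and the ketone as acceptor and must outrun homo-benzoin coupling and base-induced aldol closure: only the aldehyde has the C–H needed for the acyl anion equivalent, its two ortho substituents block intermolecular attack, the two-atom O1–C2 tether holds the ketone within reach, and a weak amine base with an acidic N-pentafluorophenyl triazolium salt keeps enolate formation at C2 low.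

**Step 7**
Reactants: 10 rac-3-hydroxy-3-[2-methoxy-4-(methoxymethoxy)phenyl]-5,7-bis(methoxymethoxy)-6,8-bis(3-methylbut-2-enyl)chroman-4-one
Product: 11 3-[2-methoxy-4-(methoxymethoxy)phenyl]-5,7-bis(methoxymethoxy)-6,8-bis(3-methylbut-2-enyl)chromen-4-one
Conditions: Burgess reagent, toluene, 60 °C
Reagents that add atoms: none
Why: Burgess dehydration: the tertiary alcohol becomes a sulfamate ester that eliminates thermally in a syn fashion, and since C2 holds the only beta hydrogens the double bond can form only between C2 and C3, under neutral conditions that spare the MOM acetals and the prenyl olefins.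

**Step 8**
Reactants: 11 3-[2-methoxy-4-(methoxymethoxy)phenyl]-5,7-bis(methoxymethoxy)-6,8-bis(3-methylbut-2-enyl)chromen-4-one
Product: 12 5,7-dihydroxy-3-(4-hydroxy-2-methoxyphenyl)-6,8-bis(3-methylbut-2-enyl)chromen-4-one
Conditions: 3 M aq HCl, MeOH, 50 °C
Reagents that add atoms: none
Why: Acid-catalysed acetal solvolysis in methanol removes the three MOM ethers as dimethoxymethane, and the reaction is to be stopped as soon as the triphenol has formed so that acid-induced cyclisation of the prenyl groups onto neighbouring free phenols does not set in.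

**Compound list**
1 | 2,4,6-trihydroxybenzaldehyde | O=Cc1c(O)cc(O)cc1O | starting material
2 | 1-bromo-3-methylbut-2-ene (prenyl bromide) | CC(C)=CCBr | starting material
3 | 2,4,6-trihydroxy-3,5-bis(3-methylbut-2-enyl)benzaldehyde | O=Cc1c(O)c(CC=C(C)C)c(O)c(CC=C(C)C)c1O | intermediate
4 | 2-hydroxy-4,6-bis(methoxymethoxy)-3,5-bis(3-methylbut-2-enyl)benzaldehyde | O=Cc1c(O)c(CC=C(C)C)c(OCOC)c(CC=C(C)C)c1OCOC | intermediate
5 | 1-(4-hydroxy-2-methoxyphenyl)ethanone | CC(=O)c1ccc(O)cc1OC | starting material
6 | 1-[2-methoxy-4-(methoxymethoxy)phenyl]ethanone | CC(=O)c1ccc(OCOC)cc1OC | intermediate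
7 | trimethyl({1-[2-methoxy-4-(methoxymethoxy)phenyl]ethenyl}oxy)silane (silyl enol ether, not isolated) | C=C(O[Si](C)(C)C)c1ccc(OCOC)cc1OC | intermediate
8 | 2-bromo-1-[2-methoxy-4-(methoxymethoxy)phenyl]ethanone | O=C(CBr)c1ccc(OCOC)cc1OC | intermediate
9 | 2,4-bis(methoxymethoxy)-6-{2-[2-methoxy-4-(methoxymethoxy)phenyl]-2-oxoethoxy}-3,5-bis(3-methylbut-2-enyl)benzaldehyde | O=Cc1c(OCC(=O)c2ccc(OCOC)cc2OC)c(CC=C(C)C)c(OCOC)c(CC=C(C)C)c1OCOC | intermediate
10 | rac-3-hydroxy-3-[2-methoxy-4-(methoxymethoxy)phenyl]-5,7-bis(methoxymethoxy)-6,8-bis(3-methylbut-2-enyl)chroman-4-one | O=C1c2c(OCOC)c(CC=C(C)C)c(OCOC)c(CC=C(C)C)c2OCC1(O)c1ccc(OCOC)cc1OC | intermediate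
11 | 3-[2-methoxy-4-(methoxymethoxy)phenyl]-5,7-bis(methoxymethoxy)-6,8-bis(3-methylbut-2-enyl)chromen-4-one | COCOc1ccc(-c2coc3c(CC=C(C)C)c(OCOC)c(CC=C(C)C)c(OCOC)c3c2=O)c(OC)c1 | intermediate
12 | 5,7-dihydroxy-3-(4-hydroxy-2-methoxyphenyl)-6,8-bis(3-methylbut-2-enyl)chromen-4-one | COc1cc(O)ccc1-c1coc2c(CC=C(C)C)c(O)c(CC=C(C)C)c(O)c2c1=O | target

**Totals**
Total step count: 8. Longest linear sequence: 6 steps (steps 1, 2, 5, 6, 7, 8; the ring B branch through steps 3 and 4 is equally long).

**Steps most likely to fail**

Step 6. Carbene addition to the doubly ortho-substituted, electron-rich formyl group may be too slow, so that enolisation at the OCH2 carbon and five-membered aldol closure onto the aldehyde take over. The fallback gives up the carbene closure for a Suzuki–Miyaura isoflavone assembly; it sets out from phenol 4 and comes back at target 12.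
- MeMgBr (THF, 0 °C) would add to 4 to give 2-(1-hydroxyethyl)-3,5-bis(methoxymethoxy)-4,6-bis(3-methylbut-2-enyl)phenol F1.
- MnO2 (CH2Cl2, rt) would oxidise it to 1-[2-hydroxy-4,6-bis(methoxymethoxy)-3,5-bis(3-methylbut-2-enyl)phenyl]ethanone F2.
- Condensation with N,N-dimethylformamide dimethyl acetal (toluene, 90 °C) would give (E)-3-(dimethylamino)-1-[2-hydroxy-4,6-bis(methoxymethoxy)-3,5-bis(3-methylbut-2-enyl)phenyl]prop-2-en-1-one F3.
- I2 (1.1 equiv) and pyridine (CHCl3, 0 °C) should close it to 3-iodo-5,7-bis(methoxymethoxy)-6,8-bis(3-methylbut-2-enyl)chromen-4-one F4; the enamine carbon is expected to react well before the prenyl olefins.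
- Coupling of F4 with purchased (4-hydroxy-2-methoxyphenyl)boronic acid (Pd(PPh3)4, a zerovalent palladium complex, K2CO3, dioxane/H2O, 80 °C) would give 3-(4-hydroxy-2-methoxyphenyl)-5,7-bis(methoxymethoxy)-6,8-bis(3-methylbut-2-enyl)chromen-4-one F5.
- Methanolic HCl as in step 8 would then release 12.

Step 1. O-alkylation and a second alkylation at an already prenylated carbon (with loss of aromaticity) compete with the double C-alkylation and may leave little of 3. The fallback installs the prenyl groups by directed ortho-metalation; it sets out from prenyl bromide 2 and purchased benzene-1,3,5-triol and comes back at phenol 4.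
- The triol would be converted (NaH, MOMCl, DMF) into 1,3,5-tris(methoxymethoxy)benzene F6.
- Lithiation between two MOM ethers (n-BuLi, THF, 0 °C), transmetalation with CuBr·SMe2 and alkylation with 2 would give 1,3,5-tris(methoxymethoxy)-2-(3-methylbut-2-enyl)benzene F7.
- Repeating the sequence would give 1,3,5-tris(methoxymethoxy)-2,4-bis(3-methylbut-2-enyl)benzene F8.
- A third lithiation at the last ring position and a DMF quench would give 2,4,6-tris(methoxymethoxy)-3,5-bis(3-methylbut-2-enyl)benzaldehyde F9.
- Brief treatment with dilute methanolic HCl at 0 °C should remove one of the two carbonyl-activated ortho MOM ethers and give 4.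

Step 5. Alkylation of the hindered, hydrogen-bonded phenol may be slow, while the carbonate base meanwhile drives aldol condensation of the product toward a 2-aroylbenzofuran. The fallback forms the same ether bond without base by a Mitsunobu reaction; it sets out from bromo ketone 8 and comes back at 9.
- HCO2Na in aqueous EtOH at reflux would convert 8, through 2-[2-methoxy-4-(methoxymethoxy)phenyl]-2-oxoethyl formate F10 that is hydrolysed in the same pot, into 2-hydroxy-1-[2-methoxy-4-(methoxymethoxy)phenyl]ethanone F11.
- Coupling of F11 with phenol 4 (PPh3, diisopropyl azodicarboxylate, THF, 0 °C → rt) would give 9.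

**Further compounds**
F1 | step 6 | 2-(1-hydroxyethyl)-3,5-bis(methoxymethoxy)-4,6-bis(3-methylbut-2-enyl)phenol (racemic) | CC(O)c1c(O)c(CC=C(C)C)c(OCOC)c(CC=C(C)C)c1OCOC
F2 | step 6 | 1-[2-hydroxy-4,6-bis(methoxymethoxy)-3,5-bis(3-methylbut-2-enyl)phenyl]ethanone | CC(=O)c1c(O)c(CC=C(C)C)c(OCOC)c(CC=C(C)C)c1OCOC
F3 | step 6 | (E)-3-(dimethylamino)-1-[2-hydroxy-4,6-bis(methoxymethoxy)-3,5-bis(3-methylbut-2-enyl)phenyl]prop-2-en-1-one | CN(C)/C=C/C(=O)c1c(O)c(CC=C(C)C)c(OCOC)c(CC=C(C)C)c1OCOC
F4 | step 6 | 3-iodo-5,7-bis(methoxymethoxy)-6,8-bis(3-methylbut-2-enyl)chromen-4-one | O=c1c(I)coc2c(CC=C(C)C)c(OCOC)c(CC=C(C)C)c(OCOC)c12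
F5 | step 6 | 3-(4-hydroxy-2-methoxyphenyl)-5,7-bis(methoxymethoxy)-6,8-bis(3-methylbut-2-enyl)chromen-4-one | COc1cc(O)ccc1-c1coc2c(CC=C(C)C)c(OCOC)c(CC=C(C)C)c(OCOC)c2c1=O
F6 | step 1 | 1,3,5-tris(methoxymethoxy)benzene | COCOc1cc(OCOC)cc(OCOC)c1
F7 | step 1 | 1,3,5-tris(methoxymethoxy)-2-(3-methylbut-2-enyl)benzene | COCOc1cc(OCOC)c(CC=C(C)C)c(OCOC)c1
F8 | step 1 | 1,3,5-tris(methoxymethoxy)-2,4-bis(3-methylbut-2-enyl)benzene | COCOc1cc(OCOC)c(CC=C(C)C)c(OCOC)c1CC=C(C)C
F9 | step 1 | 2,4,6-tris(methoxymethoxy)-3,5-bis(3-methylbut-2-enyl)benzaldehyde | O=Cc1c(OCOC)c(CC=C(C)C)c(OCOC)c(CC=C(C)C)c1OCOC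
F10 | step 5 | 2-[2-methoxy-4-(methoxymethoxy)phenyl]-2-oxoethyl formate | O=COCC(=O)c1ccc(OCOC)cc1OC
F11 | step 5 | 2-hydroxy-1-[2-methoxy-4-(methoxymethoxy)phenyl]ethanone | OCC(=O)c1ccc(OCOC)cc1OC
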